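# Proposed synthesis of (4R)-4-(3,4-dihydroxyphenyl)-6-[2-(3,4-dimethoxyphenyl)ethyl]-7-hydroxy-3,4-dihydro-2H-chromen-2-one (14)

## The problem

Compound 14 is a 4-aryl-3,4-dihydrocoumarin. Its six-membered aryl lactone is fused to ring A (C4a–C8a), which carries a hydroxyl group at C7 and a 2-(3,4-dimethoxyphenyl)ethyl chain at C6, and C4 bears a 3,4-dihydroxyphenyl group. The lactone is the only non-aromatic ring and closes readily once a free C8a phenol faces a C2 carboxyl derivative. The real task is therefore the open-chain 3,3-diarylpropanoate behind it. C4 is the only stereocentre (R), a methine between two oxygenated aryl groups, and no second stereocentre can relay configuration to it, so a chiral catalyst has to set it. Once set it is not enolisable, but it lies between two very electron-rich rings, and strong acid could cleave the C4–C4a bond reversibly, so the closing steps must be mild. The free catechol is easily oxidised, above all under base, and the aryl lactone is opened by base and by alcohols, so both should appear only at the end. Four phenols must be freed while two aryl methyl ethers stay, which points to benzyl ethers and hydrogenolysis. The enabling feature is that C3–C4 with the catechol ring on C4 is the skeleton of a styrene: C4 lacks only ring A (bond C4–C4a) and C3 lacks only the carboxyl carbon C2 (bond C2–C3), so both can be delivered across one C=C bond.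

## Retrosynthesis

**Lactone C–O bond.** The ester bond between the C8a oxygen and C2 of 14 is cut first, giving the open-chain methyl ester 13. The forward reaction is a six-membered transesterification that needs only catalytic acid. Cutting here, and not at a ring C–C bond, moves the problem to an acyclic chain in which the stereocentre is no longer part of a base- and alcohol-sensitive aryl ester. Of the four phenols of 13 only the one at C8a can reach the ester, so no regiochemical question arises.

**Phenol protection.** The four O–H groups of 13 are traced back to the four benzyl ethers of 12. Benzyl is preferred because one neutral hydrogenolysis removes all four and spares the methyl ethers, the ester and the stereocentre. Silyl ethers on a catechol would need fluoride or base, and further methyl ethers could not be told apart from the two that must stay. The forward step asks only that the diarylmethine C–C bonds resist hydrogen on palladium, which is expected since C4 bears no heteroatom.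

**Key disconnection.** In 12 the bonds C2–C3 and C4–C4a are cut together. This gives three achiral pieces: styrene 8 (C3, C4 and the catechol ring), aryl bromide 6 (ring A with its side chain) and the redox-active oxalate 11 (C2 as a latent methoxycarbonyl radical).
- Cutting C4–C4a alone would lead to a cinnamate and an aryl metal and form one bond per step.
- Cutting C4–C1' with C2–C3 would make ring A the styrene, which costs a formylation and an olefination on the longer branch where a single bromination now suffices.
- Cutting C3–C4 offers no handle for asymmetric induction.

The chosen cut forms two skeletal bonds and the only stereocentre in one operation. The methyl ester is a requirement, because the methoxycarbonyl radical keeps its CO2 unit whereas a tertiary alkoxycarbonyl radical would fragment. The forward reaction must add the radical to the CH2 terminus of 8, pass the benzylic radical to an aryl nickel species from 6 before either radical finds another partner, and let a chiral ligand on nickel fix C4.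

**Radical precursor.** The acyl–O bond of 11 is cut to N-hydroxyphthalimide 9 and methyl chlorooxoacetate 10, both commercial. The forward acylation is simple, but the product is a highly activated ester and must be kept dry.

**Styrene.** The C=C bond of 8 is cut to the commercial aldehyde 7, which already carries both benzyl ethers. A Wittig methylenation is all that is asked.

**Carbon–bromine bond.** Bromide 6 is traced to the dibenzyl ether 5. The position to be brominated is ortho to one benzyloxy group and para to the other, so it is the most nucleophilic carbon of the molecule. The forward step must brominate ring A without touching the dimethoxyphenyl ring, which is activated by only one oxygen at any position.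

**Ether and methylene.** The benzyl ethers of 5 lead to resorcinol 4, and the benzylic CH2 of 4 to the ketone of 3. The ketone is removed before benzylation so that the free ortho- and para-hydroxyl groups assist the ionic reduction and no benzyl ether meets strong acid.

**Aryl ketone.** The aryl–carbonyl bond of 3 is cut to resorcinol 1 and (3,4-dimethoxyphenyl)acetic acid 2. Direct acylation of resorcinol with an arylacetic acid is a standard route to such deoxybenzoins and places the side chain at the correct ring carbon.

## Roads not taken

**Alternative 1:** ring A is built last, beside an existing C4 stereocentre, by cutting C8a–C8, C7–C6 and C8a–C4a.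
- Forward key step: irradiation of the α-diazo enone A1 should cause a Wolff rearrangement to a vinylketene, which adds to the silyl ynol ether A2 in a [2+2] sense. On heating, the cyclobutenone opens and the dienylketene closes by 6π electrocyclisation to the phenol A3.
- Merits: the reaction type is known. The oxygenation pattern of ring A follows from the mechanism, so no halogenation selectivity arises. The C8a phenol emerges free and distinct from the silylated C7 oxygen, ready for lactonisation.
- Weak points: A1 must already contain the stereocentre, so a separate asymmetric step and a long chain extension come first. That centre is then an allylic, benzylic γ-carbon of an enone and must survive base-mediated diazo transfer and a thermal step without double-bond migration. A2 is labile. Three silyl ethers must later be removed from a catechol next to a base-sensitive lactone.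
- Comparison: this road is better in that its key step has precedent and ring A regiochemistry is guaranteed. The chosen plan sets against it three fragments of one to four steps, a stereocentre formed together with the skeleton, and a single neutral deprotection.

**Alternative 2:** the lactone is contracted in thought to a five-membered ketone, and C2–C3 is cut with the C4–H bond.
- Forward key step: the 2-(1-arylvinyl)benzaldehyde A4 should cyclise by rhodium-catalysed asymmetric hydroacylation (a catalyst of the type [Rh(BINAP)]ClO4) to the indanone A5. A later Baeyer–Villiger oxidation would insert the ring oxygen.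
- Merits: the cyclisation is intramolecular and atom-economic, and it is an established way to 3-aryl indanones of high enantiomeric purity.
- Weak points: A4 is a 1,2,4,5-tetrasubstituted benzaldehyde carrying a 1,1-diarylethene, which needs several cross-coupling and formylation steps. Decarbonylation competes with hydroacylation. In the ring expansion the migrating aryl carbon (the future C8a) has its oxygen substituent meta and not para, so aryl migration is not reinforced against CH2 migration. A peracid also meets three electron-rich arenes.
- Comparison: the enantioselectivity of this road is more secure than that of the chosen key step. The chosen plan sets against it a direct entry at the carboxyl oxidation state, no ring-expansion detour and a shorter sequence.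

**Alternative 3:** ring A is formed by cycloaddition, cutting C4a–C5 and C6–C7.
- Forward key step: the β-keto ester A6, made from a desymmetrised prochiral cyclic anhydride, is converted into the bis(silyloxy)diene A7. Diels–Alder addition of A7 to the ynone A8 and aromatisation should give the resorcinol A9, whose C6 ketone would be reduced together with the benzyl ethers.
- Merits: the source of chirality is a well-tried desymmetrisation. Ring A is formed with both oxygens and the C6 acyl group in place, with regiochemistry set by the polarity of diene and dienophile. The end game is short.
- Weak points: the sequence to A6 is long. Forming A7 needs γ-deprotonation of a β-keto ester beside a second ester of similar acidity. The chirality of A6 rests only on the difference between two carboxyl-derived arms, and any return to the cyclic anhydride during activation erases it. A8 is a terminal ynone with a doubly activated benzylic CH2 and is prone to isomerisation and polymerisation.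
- Comparison: this road is better in the reliability of its asymmetric step and in ring A regiocontrol. The chosen plan sets against it roughly half the step count and robust, storable intermediates, apart from 11.

Key step: step 7

Assumption: the sense of induction of the nickel–bis(oxazoline) catalyst in step 7 cannot be predicted for this new substrate class. The (R,R) ligand is written, and its equally accessible (S,S) antipode is to be used if the first run favours the (S) ester.

## Route

Step 1
Reactants: 1 resorcinol; 2 (3,4-dimethoxyphenyl)acetic acid
Product: 3 1-(2,4-dihydroxyphenyl)-2-(3,4-dimethoxyphenyl)ethan-1-one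
Conditions: BF3·OEt2 (neat, 5 equiv), 85 °C; then aq. NaOAc
Reagents that add atoms: none
Why: Friedel–Crafts (Nencki-type) acylation by the BF3-activated acid; resorcinol reacts ortho to one hydroxyl and para to the other, and the boron chelate of the ortho-hydroxy ketone blocks a second acylation. The dimethoxyphenyl ring of 2 is much less nucleophilic than resorcinol and should not be acylated.

Step 2
Reactants: 3 1-(2,4-dihydroxyphenyl)-2-(3,4-dimethoxyphenyl)ethan-1-one
Product: 4 4-[2-(3,4-dimethoxyphenyl)ethyl]benzene-1,3-diol
Conditions: Et3SiH (4 equiv), CF3CO2H, 0 °C → rt
Reagents that add atoms: none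
Why: Ionic hydrogenation; the protonated ketone and then the benzylic cation, both stabilised by the ortho- and para-hydroxyl groups, accept hydride from the silane, so the aryl ketone should be reduced to CH2. Phenols and aryl methyl ethers are inert to these conditions.

Step 3
Reactants: 4 4-[2-(3,4-dimethoxyphenyl)ethyl]benzene-1,3-diol
Product: 5 2,4-bis(benzyloxy)-1-[2-(3,4-dimethoxyphenyl)ethyl]benzene
Conditions: BnBr (2.4 equiv), K2CO3 (3 equiv), DMF, rt → 50 °C
Reagents that add atoms: benzyl bromide, BrCc1ccccc1
Why: Williamson ether synthesis; carbonate in a dipolar aprotic solvent favours O- over C-alkylation of the resorcinol.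

Step 4
Reactants: 5 2,4-bis(benzyloxy)-1-[2-(3,4-dimethoxyphenyl)ethyl]benzene
Product: 6 1,5-bis(benzyloxy)-2-bromo-4-[2-(3,4-dimethoxyphenyl)ethyl]benzene
Conditions: NBS (1.0 equiv), MeCN, −20 → 0 °C, dark
Reagents that add atoms: N-bromosuccinimide, O=C1CCC(=O)N1Br
Why: Electrophilic aromatic bromination; C5 of 5 is ortho to one benzyloxy group and para to the other and is activated by both, the carbon between the two ethers is hindered, and every carbon of the dimethoxyphenyl ring is activated by only one oxygen. One equivalent of reagent in the dark should therefore brominate ring A alone and leave the benzylic positions untouched.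

Step 5
Reactants: 7 3,4-bis(benzyloxy)benzaldehyde
Product: 8 3,4-bis(benzyloxy)styrene
Conditions: Ph3PCH3Br (1.3 equiv), KOtBu (1.25 equiv), THF, 0 °C → rt
Reagents that add atoms: methyltriphenylphosphonium bromide, C[P+](c1ccccc1)(c1ccccc1)c1ccccc1.[Br-]
Why: Wittig methylenation of an aromatic aldehyde with the unstabilised ylide. The electron-rich styrene should be stored cold with a radical inhibitor and used soon.

Step 6
Reactants: 9 N-hydroxyphthalimide; 10 methyl chlorooxoacetate
Product: 11 methyl (1,3-dioxoisoindolin-2-yl) oxalate
Conditions: Et3N (1.05 equiv), THF, 0 °C; filtration, crystallisation from CH2Cl2/hexane under exclusion of moisture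
Reagents that add atoms: none
Why: O-Acylation of the N-hydroxy imide by the acid chloride, the usual entry to N-acyloxyphthalimide redox-active esters. A non-aqueous work-up is chosen because the product is an activated oxalate.

Step 7
Reactants: 6 1,5-bis(benzyloxy)-2-bromo-4-[2-(3,4-dimethoxyphenyl)ethyl]benzene; 8 3,4-bis(benzyloxy)styrene; 11 methyl (1,3-dioxoisoindolin-2-yl) oxalate
Product: 12 methyl (3R)-3-{2,4-bis(benzyloxy)-5-[2-(3,4-dimethoxyphenyl)ethyl]phenyl}-3-[3,4-bis(benzyloxy)phenyl]propanoate
Conditions: NiBr2(dme) (10 mol %), (4R,4'R)-4,4'-diisopropyl-2,2'-bis(2-oxazoline) (12 mol %), Zn powder (3 equiv), DMA/THF, 10 °C; 8 (3 equiv), 11 (2.5 equiv, added over 6 h), 6 limiting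
Reagents that add atoms: none
Why: Proposed new method: Zinc reduces the divalent nickel bromide–bis(oxazoline) complex to zerovalent nickel, which inserts into the C–Br bond of 6, while a monovalent nickel species (or zinc itself) transfers one electron to 11, whose radical anion loses phthalimide anion and CO2 to leave the methoxycarbonyl radical; this radical does not shed a second CO2 at a useful rate because that would give a methyl radical. The acyl-type radical adds to the CH2 terminus of 8 (bond C2–C3), the resulting benzylic radical is captured by the divalent aryl nickel complex, and reductive elimination from trivalent nickel forms C4–C4a and returns monovalent nickel to the cycle. The closest known reaction type is the nickel-catalysed enantioselective reductive three-component alkyl-arylation of alkenes with redox-active esters and aryl halides; untested here are an alkoxycarbonyl radical as the first partner and an ortho-alkoxylated, electron-rich aryl bromide as the second. No ring is closed in this step. The one new stereocentre, C4 (R), is controlled by the C2-symmetric bis(oxazoline) on nickel, which differentiates the two faces of the planar benzylic radical at capture and in the reductive elimination that follows; the substrates are achiral and exert no bias of their own. Regioselectivity is secured by the aryl group of 8, since only attack at the unsubstituted carbon gives a stabilised benzylic radical. Chemoselectivity for the three-component product over direct union of the aryl nickel species with the methoxycarbonyl radical, over dimerisation of the benzylic radical and over reduction of 6 is to be secured by the threefold excess of 8, by slow addition of 11 and by keeping 6 as the limiting partner. Benzyl and methyl aryl ethers and the ester are inert to zinc and low-valent nickel at this temperature.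

Step 8
Reactants: 12 methyl (3R)-3-{2,4-bis(benzyloxy)-5-[2-(3,4-dimethoxyphenyl)ethyl]phenyl}-3-[3,4-bis(benzyloxy)phenyl]propanoate
Product: 13 methyl (3R)-3-(3,4-dihydroxyphenyl)-3-{2,4-dihydroxy-5-[2-(3,4-dimethoxyphenyl)ethyl]phenyl}propanoate
Conditions: H2 (1 atm), Pd/C (10 wt %), THF/MeOH, rt, then handled under Ar
Reagents that add atoms: none
Why: Hydrogenolysis of the four aryl benzyl ethers under neutral conditions; the methyl ethers, the ester and the C4–aryl bonds (no benzylic heteroatom) are not affected, so the configuration is kept. Methanol as co-solvent holds the product in the open ester form.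

Step 9
Reactants: 13 methyl (3R)-3-(3,4-dihydroxyphenyl)-3-{2,4-dihydroxy-5-[2-(3,4-dimethoxyphenyl)ethyl]phenyl}propanoate
Product: 14 (4R)-4-(3,4-dihydroxyphenyl)-6-[2-(3,4-dimethoxyphenyl)ethyl]-7-hydroxy-3,4-dihydro-2H-chromen-2-one
Conditions: p-TsOH·H2O (10 mol %), toluene/1,4-dioxane, 4 Å MS, 70 °C, Ar
Reagents that add atoms: none
Why: Acid-catalysed intramolecular transesterification (lactonisation); only the C8a phenol can reach the ester through a six-membered transition state, and trapping of methanol on the sieves drives the equilibrium to the lactone. C4 takes no part, so the R configuration is retained.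

## Compound list

1 | resorcinol (benzene-1,3-diol) | Oc1cccc(O)c1 | starting material
2 | (3,4-dimethoxyphenyl)acetic acid | COc1ccc(CC(=O)O)cc1OC | starting material
3 | 1-(2,4-dihydroxyphenyl)-2-(3,4-dimethoxyphenyl)ethan-1-one | COc1ccc(CC(=O)c2ccc(O)cc2O)cc1OC | intermediate
4 | 4-[2-(3,4-dimethoxyphenyl)ethyl]benzene-1,3-diol | COc1ccc(CCc2ccc(O)cc2O)cc1OC | intermediate
5 | 2,4-bis(benzyloxy)-1-[2-(3,4-dimethoxyphenyl)ethyl]benzene | COc1ccc(CCc2ccc(OCc3ccccc3)cc2OCc2ccccc2)cc1OC | intermediate
6 | 1,5-bis(benzyloxy)-2-bromo-4-[2-(3,4-dimethoxyphenyl)ethyl]benzene | COc1ccc(CCc2cc(Br)c(OCc3ccccc3)cc2OCc2ccccc2)cc1OC | intermediate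
7 | 3,4-bis(benzyloxy)benzaldehyde | O=Cc1ccc(OCc2ccccc2)c(OCc2ccccc2)c1 | starting material
8 | 3,4-bis(benzyloxy)styrene | C=Cc1ccc(OCc2ccccc2)c(OCc2ccccc2)c1 | intermediate
9 | N-hydroxyphthalimide | O=C1c2ccccc2C(=O)N1O | starting material
10 | methyl chlorooxoacetate | COC(=O)C(=O)Cl | starting material
11 | methyl (1,3-dioxoisoindolin-2-yl) oxalate | COC(=O)C(=O)ON1C(=O)c2ccccc2C1=O | intermediate
12 | methyl (3R)-3-{2,4-bis(benzyloxy)-5-[2-(3,4-dimethoxyphenyl)ethyl]phenyl}-3-[3,4-bis(benzyloxy)phenyl]propanoate | COC(=O)C[C@@H](c1cc(CCc2ccc(OC)c(OC)c2)c(OCc2ccccc2)cc1OCc1ccccc1)c1ccc(OCc2ccccc2)c(OCc2ccccc2)c1 | intermediate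
13 | methyl (3R)-3-(3,4-dihydroxyphenyl)-3-{2,4-dihydroxy-5-[2-(3,4-dimethoxyphenyl)ethyl]phenyl}propanoate | COC(=O)C[C@@H](c1cc(CCc2ccc(OC)c(OC)c2)c(O)cc1O)c1ccc(O)c(O)c1 | intermediate
14 | (4R)-4-(3,4-dihydroxyphenyl)-6-[2-(3,4-dimethoxyphenyl)ethyl]-7-hydroxy-3,4-dihydro-2H-chromen-2-one | COc1ccc(CCc2cc3c(cc2O)OC(=O)C[C@@H]3c2ccc(O)c(O)c2)cc1OC | target

## Step count and risk

Total: 9 steps. Longest linear sequence: 7 steps (steps 1, 2, 3, 4, 7, 8, 9, from resorcinol 1).

**Step 7 (key step, proposed new method).** Three processes are most likely to go wrong.
- Direct coupling of the methoxycarbonyl radical with the aryl nickel species, giving two-component ester formation on ring A, because the ortho-benzyloxy group slows capture of the bulky benzylic radical.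
- Dimerisation of the benzylic radical or hydrodebromination of 6, if oxidative addition of the electron-rich bromide lags behind radical generation.
- Low or wrong-sense enantioinduction with a ligand class not tested on this radical.

Fallback by known chemistry, setting out from 6 and returning at 12: a Heck reaction of 6 with methyl acrylate (Pd(OAc)2, P(o-tol)3, Et3N, DMF, 100 °C) should give methyl (2E)-3-{2,4-bis(benzyloxy)-5-[2-(3,4-dimethoxyphenyl)ethyl]phenyl}prop-2-enoate F1. Rhodium-catalysed asymmetric conjugate addition of commercial [3,4-bis(benzyloxy)phenyl]boronic acid to F1 ([RhCl(C2H4)2]2, chiral bicyclo[2.2.2]octa-2,5-diene ligand, aq. KOH, dioxane, 50 °C) then forms the bond from C4 to the catechol ring and the stereocentre. The ligand enantiomer is chosen so that the aryl group adds to the face giving (3R)-12. This gives up the one-step union for two steps of established type.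

**Step 4.** Competing bromination of the dimethoxyphenyl ring, or double bromination, may occur if the reactivity gap between the two alkoxyarenes is smaller than expected. Fallback, setting out from 4 and returning at 6: bromination is moved before benzylation, where the free resorcinol is far more nucleophilic than any anisole-type ring. NBS (1.0 equiv, MeCN, −40 °C) should give 4-bromo-6-[2-(3,4-dimethoxyphenyl)ethyl]benzene-1,3-diol F2, and benzylation of F2 (BnBr, K2CO3, DMF) gives 6.

**Step 6.** Hydrolysis of the activated oxalate during isolation, or its decomposition by residual amine, may occur because N-acyloxyphthalimides of oxalic half-esters are strong acylating agents. Fallback, setting out from 9 and returning at 11: 9 is first deprotonated with KOtBu in THF and the dry salt potassium 1,3-dioxoisoindolin-2-olate F3 is collected. F3 is then acylated with 10 in MeCN at 0 °C, so that only insoluble potassium chloride has to be filtered off and neither amine nor water touches the product.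

**Step 9.** Ring closure may stay incomplete because the transesterification is reversible. Erosion of configuration is possible through acid-induced reversible cleavage of the C4–C4a bond in the very electron-rich diarylmethane, and the catechol may oxidise on prolonged heating. Fallback, setting out from 12 and returning at 14: the ester is saponified before deprotection (LiOH, THF/H2O, rt; aq. HCl) to (3R)-3-{2,4-bis(benzyloxy)-5-[2-(3,4-dimethoxyphenyl)ethyl]phenyl}-3-[3,4-bis(benzyloxy)phenyl]propanoic acid F4. Hydrogenolysis (H2, Pd/C, EtOAc/AcOH, rt) should give (3R)-3-(3,4-dihydroxyphenyl)-3-{2,4-dihydroxy-5-[2-(3,4-dimethoxyphenyl)ethyl]phenyl}propanoic acid F5. The free hydroxy acid should close to 14 with loss of water on concentration from acetic acid at or near room temperature, without strong acid or heating.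

## Further compounds

F1 | step 7 | methyl (2E)-3-{2,4-bis(benzyloxy)-5-[2-(3,4-dimethoxyphenyl)ethyl]phenyl}prop-2-enoate | COC(=O)/C=C/c1cc(CCc2ccc(OC)c(OC)c2)c(OCc2ccccc2)cc1OCc1ccccc1
F2 | step 4 | 4-bromo-6-[2-(3,4-dimethoxyphenyl)ethyl]benzene-1,3-diol | COc1ccc(CCc2cc(Br)c(O)cc2O)cc1OC
F3 | step 6 | potassium 1,3-dioxoisoindolin-2-olate | [K+].[O-]N1C(=O)c2ccccc2C1=O
F4 | step 9 | (3R)-3-{2,4-bis(benzyloxy)-5-[2-(3,4-dimethoxyphenyl)ethyl]phenyl}-3-[3,4-bis(benzyloxy)phenyl]propanoic acid | OC(=O)C[C@@H](c1cc(CCc2ccc(OC)c(OC)c2)c(OCc2ccccc2)cc1OCc1ccccc1)c1ccc(OCc2ccccc2)c(OCc2ccccc2)c1
F5 | step 9 | (3R)-3-(3,4-dihydroxyphenyl)-3-{2,4-dihydroxy-5-[2-(3,4-dimethoxyphenyl)ethyl]phenyl}propanoic acid | OC(=O)C[C@@H](c1cc(CCc2ccc(OC)c(OC)c2)c(O)cc1O)c1ccc(O)c(O)c1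
A1 | alternative 1 | methyl (3S,4E)-3-[3,4-bis(tert-butyldimethylsilyloxy)phenyl]-7-diazo-9-(3,4-dimethoxyphenyl)-6-oxonon-4-enoate | COC(=O)C[C@@H](/C=C/C(=O)C(=[N+]=[N-])CCc1ccc(OC)c(OC)c1)c1ccc(O[Si](C)(C)C(C)(C)C)c(O[Si](C)(C)C(C)(C)C)c1
A2 | alternative 1 | (triisopropylsiloxy)acetylene | C#CO[Si](C(C)C)(C(C)C)C(C)C
A3 | alternative 1 | methyl (3R)-3-[3,4-bis(tert-butyldimethylsilyloxy)phenyl]-3-{5-[2-(3,4-dimethoxyphenyl)ethyl]-2-hydroxy-4-(triisopropylsilyloxy)phenyl}propanoate | COC(=O)C[C@@H](c1cc(CCc2ccc(OC)c(OC)c2)c(O[Si](C(C)C)(C(C)C)C(C)C)cc1O)c1ccc(O[Si](C)(C)C(C)(C)C)c(O[Si](C)(C)C(C)(C)C)c1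
A4 | alternative 2 | 5-(benzyloxy)-2-{1-[3,4-bis(benzyloxy)phenyl]ethenyl}-4-[2-(3,4-dimethoxyphenyl)ethyl]benzaldehyde | O=Cc1cc(OCc2ccccc2)c(CCc2ccc(OC)c(OC)c2)cc1C(=C)c1ccc(OCc2ccccc2)c(OCc2ccccc2)c1
A5 | alternative 2 | (3R)-6-(benzyloxy)-3-[3,4-bis(benzyloxy)phenyl]-5-[2-(3,4-dimethoxyphenyl)ethyl]indan-1-one | O=C1C[C@H](c2ccc(OCc3ccccc3)c(OCc3ccccc3)c2)c2cc(CCc3ccc(OC)c(OC)c3)c(OCc3ccccc3)cc21
A6 | alternative 3 | dimethyl (3R)-3-[3,4-bis(benzyloxy)phenyl]-5-oxoheptanedioate | COC(=O)C[C@@H](CC(=O)CC(=O)OC)c1ccc(OCc2ccccc2)c(OCc2ccccc2)c1
A7 | alternative 3 | methyl (3S)-3-[3,4-bis(benzyloxy)phenyl]-7-methoxy-5,7-bis(trimethylsilyloxy)hepta-4,6-dienoate (mixture of alkene isomers) | COC(=O)C[C@@H](C=C(O[Si](C)(C)C)C=C(OC)O[Si](C)(C)C)c1ccc(OCc2ccccc2)c(OCc2ccccc2)c1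
A8 | alternative 3 | 1-(3,4-dimethoxyphenyl)but-3-yn-2-one | C#CC(=O)Cc1ccc(OC)c(OC)c1
A9 | alternative 3 | methyl (3R)-3-[3,4-bis(benzyloxy)phenyl]-3-{5-[(3,4-dimethoxyphenyl)acetyl]-2,4-dihydroxyphenyl}propanoate | COC(=O)C[C@@H](c1cc(C(=O)Cc2ccc(OC)c(OC)c2)c(O)cc1O)c1ccc(OCc2ccccc2)c(OCc2ccccc2)c1
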